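Ring C is cut at O1–C2 and C3–C4. The feature exploited is that C4, C4a, C8a and O1 of rings A and C form the heterodiene of an ortho-quinone methide, while C2=C3 is the vinyl group of a ring B styrene. One chiral-acid-catalysed hetero-Diels–Alder step therefore forms both bonds, closes ring C and sets C2, with all three prenyl groups already present. The precursor is a hexasubstituted salicylaldehyde dimethyl acetal (free phenol as the future O1, two MOM ethers, two prenyl groups), used together with a MOM-protected 5-prenyl-4-vinylguaiacol. The C4 methoxy group left by the acetal is a latent ketone.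

Key step: step 7

Remark: 5-bromovanillin and tributyl(3-methylbut-2-enyl)stannane are treated as purchasable. The antipode of the chiral acid that leads to the 2S series cannot be predicted reliably and is to be fixed by one pilot run.

Step 1
Reactants: 1 2,4,6-trihydroxybenzaldehyde; 2 prenyl bromide
Product: 3 2,4,6-trihydroxy-3,5-bis(3-methylbut-2-enyl)benzaldehyde
Conditions: 2 (2.2 equiv), 10% aq KOH, 0 °C to rt; then 1 M HCl
Reagents that add atoms: none
Why: Phenoxide C-alkylation of the phloroglucinol core (Friedel–Crafts-type allylation), in which water solvates the oxygens so that the soft allylic bromide should react at the two equivalent free ring carbons, the non-enolisable aldehyde being inert to cold aqueous KOH.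

Step 2
Reactants: 3 2,4,6-trihydroxy-3,5-bis(3-methylbut-2-enyl)benzaldehyde
Product: 4 2-hydroxy-4,6-bis(methoxymethoxy)-3,5-bis(3-methylbut-2-enyl)benzaldehyde
Conditions: MOMCl (2.3 equiv), i-Pr2NEt (3 equiv), CH2Cl2, 0 °C to rt
Reagents that add atoms: chloromethyl methyl ether, COCCl
Why: Williamson-type O-alkylation with a hard electrophile should etherify the 4-OH and one of the two equivalent ortho OH groups, whereas the last ortho OH is locked in a hydrogen bond to the aldehyde and stays free to become O1.

Step 3
Reactants: 4 2-hydroxy-4,6-bis(methoxymethoxy)-3,5-bis(3-methylbut-2-enyl)benzaldehyde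
Product: 5 2-(dimethoxymethyl)-3,5-bis(methoxymethoxy)-4,6-bis(3-methylbut-2-enyl)phenol
Conditions: HC(OMe)3 (10 equiv), PPTS (5 mol%), MeOH, rt; Et3N quench, filtration through basic alumina, used at once
Reagents that add atoms: trimethyl orthoformate, COC(OC)OC; methanol, CO
Why: Acid-catalysed acetalisation driven by the orthoester as water scavenger, with PPTS too weak to touch MOM ethers or prenyl groups and the base quench keeping the electron-rich salicyl acetal from losing methanol before it is needed.

Step 4
Reactants: 6 5-bromovanillin (3-bromo-4-hydroxy-5-methoxybenzaldehyde)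
Product: 7 3-bromo-5-methoxy-4-(methoxymethoxy)benzaldehyde
Conditions: MOMCl (1.3 equiv), i-Pr2NEt (2 equiv), CH2Cl2, 0 °C to rt
Reagents that add atoms: chloromethyl methyl ether, COCCl
Why: Williamson-type O-alkylation of the single phenol, which masks the acidic OH for the coupling and the ylide step and matches the ring A protecting groups so that one final operation removes all three.

Step 5
Reactants: 7 3-bromo-5-methoxy-4-(methoxymethoxy)benzaldehyde; 8 tributyl(3-methylbut-2-enyl)stannane
Product: 9 3-methoxy-4-(methoxymethoxy)-5-(3-methylbut-2-enyl)benzaldehyde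
Conditions: 8 (1.3 equiv), Pd(PPh3)4 (5 mol%), DMF, 100 °C
Reagents that add atoms: none
Why: Stille cross-coupling under neutral conditions tolerates the aldehyde and the MOM ether, and reductive elimination at the less hindered allyl terminus should give the linear prenyl arene and not the 1,1-dimethylallyl isomer.

Step 6
Reactants: 9 3-methoxy-4-(methoxymethoxy)-5-(3-methylbut-2-enyl)benzaldehyde
Product: 10 5-ethenyl-1-methoxy-2-(methoxymethoxy)-3-(3-methylbut-2-enyl)benzene
Conditions: Ph3PCH3Br (1.4 equiv), KOtBu (1.3 equiv), THF, 0 °C to rt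
Reagents that add atoms: methyltriphenylphosphonium bromide, C[P+](c1ccccc1)(c1ccccc1)c1ccccc1.[Br-]
Why: Wittig methylenation of a non-enolisable aryl aldehyde with the unstabilised ylide, to which the MOM ether and the prenyl group are inert.

Step 7
Reactants: 5 2-(dimethoxymethyl)-3,5-bis(methoxymethoxy)-4,6-bis(3-methylbut-2-enyl)phenol; 10 5-ethenyl-1-methoxy-2-(methoxymethoxy)-3-(3-methylbut-2-enyl)benzene
Product: 12 (2S,4S)-4-methoxy-5,7-bis(methoxymethoxy)-2-[3-methoxy-4-(methoxymethoxy)-5-(3-methylbut-2-enyl)phenyl]-6,8-bis(3-methylbut-2-enyl)chromane, via 4-methoxy ortho-quinone methide 11 (not isolated)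
Conditions: confined chiral imidodiphosphoric acid HN[P(=O)(O2Ar*)]2 built from two 3,3′-bis(2,4,6-triethylphenyl)-BINOL units (5 mol%), 10 (2 equiv), 5 added over 6 h, 5 Å MS, toluene, −30 °C; Et3N quench
Reagents that add atoms: none
Why: Proposed new method: the acid protonates an acetal oxygen of 5, methanol leaves (held by the sieves) and the 4-methoxy ortho-quinone methide 11 remains paired with the chiral anion as its O-protonated oxocarbenium form, anchored through the ring A phenol; the CH2 terminus of styrene 10 then bonds to the methide carbon (future C4) while the phenolic oxygen closes on the developing benzylic cation (future C2), an asynchronous inverse-electron-demand hetero-Diels–Alder reaction driven by rearomatisation of ring A. The closest known reaction types are the racemic acid-promoted [4+2] of alkoxy ortho-quinone methides from salicylaldehyde acetals with styrenes, chiral phosphoric acid catalysed cycloadditions of 4-aryl ortho-quinone methides with styrenes and the intramolecular confined-acid variant with tethered alkenes, whereas an intermolecular enantioselective alkoxy version has not been shown. Ring C is closed as a six-membered ring by intermolecular [4+2] cycloaddition, O1–C2 and C3–C4 forming in the same event. C4 is set by the face of 11 that the catalyst pocket leaves open and C2 follows from it through the endo approach of the ring B aryl group (2,4-cis), the catalyst antipode being chosen to give 2S. The step needs regioselectivity, which the polarity of both partners secures (nucleophilic CH2 to electrophilic C4, O1 to benzylic C2), and chemoselectivity for the terminal styrene over the prenyl alkenes, which rests on its para oxygen donor, its easier fit in the confined pocket, the excess of 10 and the slow addition of 5, while the fully substituted ring A offers no site for Friedel–Crafts side reactions. Any 2,4-trans adduct is removed by chromatography at this stage, because its C2 configuration is not secured once C4 is erased.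

Step 8
Reactants: 12 (2S,4S)-4-methoxy-5,7-bis(methoxymethoxy)-2-[3-methoxy-4-(methoxymethoxy)-5-(3-methylbut-2-enyl)phenyl]-6,8-bis(3-methylbut-2-enyl)chromane
Product: 13 (2S)-5,7-bis(methoxymethoxy)-2-[3-methoxy-4-(methoxymethoxy)-5-(3-methylbut-2-enyl)phenyl]-6,8-bis(3-methylbut-2-enyl)chroman-4-ol (mixture of C4 epimers)
Conditions: TsOH·H2O (5 mol%), THF/H2O 4:1, 0 °C to rt
Reagents that add atoms: water, O
Why: SN1 solvolysis, in which the C4 methyl ether, benzylic to a ring with oxygen donors at both ortho positions and the para position (O1, 5-O, 7-O), ionises under catalytic acid and excess water traps the cation, while MOM ethers, prenyl groups and C2 (not part of the cation) stay untouched and the C4 epimer mixture is of no consequence.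

Step 9
Reactants: 13 (2S)-5,7-bis(methoxymethoxy)-2-[3-methoxy-4-(methoxymethoxy)-5-(3-methylbut-2-enyl)phenyl]-6,8-bis(3-methylbut-2-enyl)chroman-4-ol
Product: 14 (2S)-5,7-bis(methoxymethoxy)-2-[3-methoxy-4-(methoxymethoxy)-5-(3-methylbut-2-enyl)phenyl]-6,8-bis(3-methylbut-2-enyl)chroman-4-one
Conditions: Dess–Martin periodinane (1.3 equiv), pyridine (3 equiv), CH2Cl2, 0 °C to rt
Reagents that add atoms: none
Why: Dess–Martin oxidation converges both C4 epimers on the ketone, pyridine buffering the acetic acid so that the acid-labile benzylic alcohol does not ionise, and neither the trisubstituted alkenes nor the MOM ethers react.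

Step 10
Reactants: 14 (2S)-5,7-bis(methoxymethoxy)-2-[3-methoxy-4-(methoxymethoxy)-5-(3-methylbut-2-enyl)phenyl]-6,8-bis(3-methylbut-2-enyl)chroman-4-one
Product: 15 (2S)-5,7-dihydroxy-2-[4-hydroxy-3-methoxy-5-(3-methylbut-2-enyl)phenyl]-6,8-bis(3-methylbut-2-enyl)chroman-4-one (CNP0235424.1)
Conditions: 3 M aq HCl/MeOH 1:5, rt to 40 °C, stopped at full conversion
Reagents that add atoms: none
Why: Acid-catalysed methanolysis of the three MOM acetals (transacetalisation to dimethoxymethane), under which the 2S centre should hold because it is not enolisable and ring-opening to the chalcone needs base, dilute acid at moderate temperature being the usual way to unmask prenylated phenols without cyclising them to chromans.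

Compound list
1 | 2,4,6-trihydroxybenzaldehyde | O=Cc1c(O)cc(O)cc1O | starting material
2 | prenyl bromide (1-bromo-3-methylbut-2-ene) | CC(C)=CCBr | starting material
3 | 2,4,6-trihydroxy-3,5-bis(3-methylbut-2-enyl)benzaldehyde | O=Cc1c(O)c(CC=C(C)C)c(O)c(CC=C(C)C)c1O | intermediate
4 | 2-hydroxy-4,6-bis(methoxymethoxy)-3,5-bis(3-methylbut-2-enyl)benzaldehyde | O=Cc1c(O)c(CC=C(C)C)c(OCOC)c(CC=C(C)C)c1OCOC | intermediate
5 | 2-(dimethoxymethyl)-3,5-bis(methoxymethoxy)-4,6-bis(3-methylbut-2-enyl)phenol | COC(OC)c1c(O)c(CC=C(C)C)c(OCOC)c(CC=C(C)C)c1OCOC | intermediate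
6 | 5-bromovanillin (3-bromo-4-hydroxy-5-methoxybenzaldehyde) | COc1cc(C=O)cc(Br)c1O | starting material
7 | 3-bromo-5-methoxy-4-(methoxymethoxy)benzaldehyde | COCOc1c(Br)cc(C=O)cc1OC | intermediate
8 | tributyl(3-methylbut-2-enyl)stannane | CCCC[Sn](CCCC)(CCCC)CC=C(C)C | starting material
9 | 3-methoxy-4-(methoxymethoxy)-5-(3-methylbut-2-enyl)benzaldehyde | COCOc1c(CC=C(C)C)cc(C=O)cc1OC | intermediate
10 | 5-ethenyl-1-methoxy-2-(methoxymethoxy)-3-(3-methylbut-2-enyl)benzene | COc1cc(C=C)cc(CC=C(C)C)c1OCOC | intermediate
11 | 6-(methoxymethylidene)-3,5-bis(methoxymethoxy)-2,4-bis(3-methylbut-2-enyl)cyclohexa-2,4-dien-1-one (4-methoxy ortho-quinone methide; geometry of the exocyclic C=C not assigned) | COC=C1C(=O)C(CC=C(C)C)=C(OCOC)C(CC=C(C)C)=C1OCOC | intermediate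
12 | (2S,4S)-4-methoxy-5,7-bis(methoxymethoxy)-2-[3-methoxy-4-(methoxymethoxy)-5-(3-methylbut-2-enyl)phenyl]-6,8-bis(3-methylbut-2-enyl)chromane (2,4-cis) | COc1cc([C@@H]2C[C@H](OC)c3c(OCOC)c(CC=C(C)C)c(OCOC)c(CC=C(C)C)c3O2)cc(CC=C(C)C)c1OCOC | intermediate
13 | (2S)-5,7-bis(methoxymethoxy)-2-[3-methoxy-4-(methoxymethoxy)-5-(3-methylbut-2-enyl)phenyl]-6,8-bis(3-methylbut-2-enyl)chroman-4-ol (C4 epimers) | COc1cc([C@@H]2CC(O)c3c(OCOC)c(CC=C(C)C)c(OCOC)c(CC=C(C)C)c3O2)cc(CC=C(C)C)c1OCOC | intermediate
14 | (2S)-5,7-bis(methoxymethoxy)-2-[3-methoxy-4-(methoxymethoxy)-5-(3-methylbut-2-enyl)phenyl]-6,8-bis(3-methylbut-2-enyl)chroman-4-one | COc1cc([C@@H]2CC(=O)c3c(OCOC)c(CC=C(C)C)c(OCOC)c(CC=C(C)C)c3O2)cc(CC=C(C)C)c1OCOC | intermediate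
15 | (2S)-5,7-dihydroxy-2-[4-hydroxy-3-methoxy-5-(3-methylbut-2-enyl)phenyl]-6,8-bis(3-methylbut-2-enyl)chroman-4-one | COc1cc([C@@H]2CC(=O)c3c(O)c(CC=C(C)C)c(O)c(CC=C(C)C)c3O2)cc(CC=C(C)C)c1O | target

Total step count: 10. Longest linear sequence: 7 steps (steps 1, 2, 3, 7, 8, 9, 10); steps 4–6 form the ring B branch.

Steps most likely to fail

Step 7 (Proposed new method). The ion pair may fail to discriminate the faces of the quinone methide, so that enantioselectivity is poor, or the prenyl alkenes may compete for the cation and give oligomers. The fallback uses known chemistry and sets out from 5 and 10. The cycloaddition is run with an achiral acid, diphenyl phosphate (10 mol%) in toluene at 0 °C, which should give the 2,4-cis adduct as the racemate, that is 12 mixed with its (2R,4R)-configured mirror image F1. Hydrolysis and oxidation as in steps 8 and 9 carry the pair through the (2R)-chroman-4-ol F2 to the racemic ketone, 14 together with the (2R)-tris-MOM chroman-4-one F3. Preparative HPLC on amylose tris(3,5-dimethylphenylcarbamate) with hexane/i-PrOH separates the enantiomers, and the route is rejoined at 14.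

Step 1. O-alkylation and a second alkylation at an already substituted ring carbon (dearomatised gem-diprenyl products) may consume most of the material. The fallback sets out from prenyl bromide 2 and commercial phloroglucinol and builds the pattern by directed ortho-metalation. Phloroglucinol is converted with MOMCl/NaH in DMF to 1,3,5-tris(methoxymethoxy)benzene F4. n-BuLi (THF, 0 °C) lithiates between two MOM ethers, and 2 with catalytic CuBr·SMe2 gives 1,3,5-tris(methoxymethoxy)-2-(3-methylbut-2-enyl)benzene F5. A second identical cycle gives 1,3,5-tris(methoxymethoxy)-2,4-bis(3-methylbut-2-enyl)benzene F6. A third lithiation at the last ring CH followed by DMF gives 2,4,6-tris(methoxymethoxy)-3,5-bis(3-methylbut-2-enyl)benzaldehyde F7. Dilute methanolic HCl at 0 °C then removes one of the two equivalent MOM groups ortho to the aldehyde; the freed, hydrogen-bonded phenol slows further cleavage. The route is rejoined at 4.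

Step 10. The protic acid may cyclise prenyl groups onto the freed ortho phenols (chroman formation) or slowly erode C2 through reversible ring-opening. The fallback sets out from 14 and exchanges the protecting groups under aprotic, amine-buffered conditions. TMSOTf with 2,2′-bipyridyl in MeCN at 0 °C converts aryl MOM ethers into aryl trimethylsilyl ethers and should give the tris(trimethylsilyl) ether of the target F8. Stirring with water/MeOH at neutral pH then hydrolyses the silyl ethers, and the route is rejoined at 15.

Further compounds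
F1 | step 7 | (2R,4R)-4-methoxy-5,7-bis(methoxymethoxy)-2-[3-methoxy-4-(methoxymethoxy)-5-(3-methylbut-2-enyl)phenyl]-6,8-bis(3-methylbut-2-enyl)chromane | COc1cc([C@H]2C[C@@H](OC)c3c(OCOC)c(CC=C(C)C)c(OCOC)c(CC=C(C)C)c3O2)cc(CC=C(C)C)c1OCOC
F2 | step 7 | (2R)-5,7-bis(methoxymethoxy)-2-[3-methoxy-4-(methoxymethoxy)-5-(3-methylbut-2-enyl)phenyl]-6,8-bis(3-methylbut-2-enyl)chroman-4-ol (C4 epimers) | COc1cc([C@H]2CC(O)c3c(OCOC)c(CC=C(C)C)c(OCOC)c(CC=C(C)C)c3O2)cc(CC=C(C)C)c1OCOC
F3 | step 7 | (2R)-5,7-bis(methoxymethoxy)-2-[3-methoxy-4-(methoxymethoxy)-5-(3-methylbut-2-enyl)phenyl]-6,8-bis(3-methylbut-2-enyl)chroman-4-one | COc1cc([C@H]2CC(=O)c3c(OCOC)c(CC=C(C)C)c(OCOC)c(CC=C(C)C)c3O2)cc(CC=C(C)C)c1OCOC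
F4 | step 1 | 1,3,5-tris(methoxymethoxy)benzene | COCOc1cc(OCOC)cc(OCOC)c1
F5 | step 1 | 1,3,5-tris(methoxymethoxy)-2-(3-methylbut-2-enyl)benzene | COCOc1cc(OCOC)c(CC=C(C)C)c(OCOC)c1
F6 | step 1 | 1,3,5-tris(methoxymethoxy)-2,4-bis(3-methylbut-2-enyl)benzene | COCOc1cc(OCOC)c(CC=C(C)C)c(OCOC)c1CC=C(C)C
F7 | step 1 | 2,4,6-tris(methoxymethoxy)-3,5-bis(3-methylbut-2-enyl)benzaldehyde | O=Cc1c(OCOC)c(CC=C(C)C)c(OCOC)c(CC=C(C)C)c1OCOC
F8 | step 10 | (2S)-2-[3-methoxy-5-(3-methylbut-2-enyl)-4-(trimethylsilyloxy)phenyl]-6,8-bis(3-methylbut-2-enyl)-5,7-bis(trimethylsilyloxy)chroman-4-one | COc1cc([C@@H]2CC(=O)c3c(O[Si](C)(C)C)c(CC=C(C)C)c(O[Si](C)(C)C)c(CC=C(C)C)c3O2)cc(CC=C(C)C)c1O[Si](C)(C)C
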